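**Retrosynthetic overview**
1. Target 18 is a fulvic-acid-type half (1H-pyrano[4,3-b]chromen-10-one locants: C1 acetal CH, C3 ketal C) joined to a citromycetin-type half (primed pyrano[3,2-c]chromen-4-one locants: C2' ketal C, C3' CH) through the C1–C3' bond and the C3–O–C2' ketal bridge; configuration (1S,3R,2'S,3'S).
2. Last operation removes two aryl TIPS ethers and two benzyl esters from 16.
3. Cage disconnection (C1–C3' plus three C–O bonds): electrophile 10 (a masked pyrano[4,3-b]chromenylium) and nucleophile 13, which is made from 10 itself by reduction and ring transposition.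
4. Key C–C disconnection: the aryl–C(=O) bond of 10, made from the formyl carbon of pyranone aldehyde 9 (as a nucleophilic acyl radical, an acyl anion equivalent) and a CH carbon of quinone ester 4, both electrophilic in the ground state.
5. Ring order: 4-pyranone (9), then the arene as an acylhydroquinone (10), then the chromanone of 13, then chromone, pyran, dioxane ketal and dihydropyranone of the cage in one cascade.

Assumption: the drawn relative configuration (dihydropyranone cis-fused on the face of the dioxabicyclononane opposite the chromone bridge) is the thermodynamic one, so only C1 needs external control; the enantiomer of the catalyst that delivers (1S) is to be established on the first run.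

**Step 1**
Reactants: 1 2,3-dihydroxybenzoic acid
Product: 3 benzyl 2-hydroxy-3-[(triisopropylsilyl)oxy]benzoate, via benzyl 2,3-dihydroxybenzoate 2 (not isolated)
Conditions: KHCO3 (1.1 equiv), BnBr (1.05 equiv), DMF, 40 °C; then imidazole (3 equiv), TIPSCl (1.5 equiv), rt
Reagents that add atoms: benzyl bromide BrCc1ccccc1; chlorotriisopropylsilane CC(C)[Si](Cl)(C(C)C)C(C)C
Why: Carboxylate O-alkylation (KHCO3 deprotonates only the acid) followed by imidazole-promoted silylation of the 3-OH, the 2-OH being held in the salicylate hydrogen bond and flanked on both sides; no stereocentre.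

**Step 2**
Reactants: 3 benzyl 2-hydroxy-3-[(triisopropylsilyl)oxy]benzoate
Product: 4 benzyl 3,6-dioxo-5-[(triisopropylsilyl)oxy]cyclohexa-1,4-diene-1-carboxylate
Conditions: K2[ON(SO3)2] (Fremy's salt, 2.5 equiv), KH2PO4, acetone–H2O, 0 °C to rt
Reagents that add atoms: potassium nitrosodisulfonate K2[ON(SO3)2] [K+].[K+].[O]N(S(=O)(=O)[O-])S(=O)(=O)[O-]
Why: Teuber oxidation, in which one nitroxyl radical abstracts the phenolic hydrogen and a second oxygenates the free para position, giving the para-quinone because both ortho positions are blocked.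

**Step 3**
Reactants: 5 2,2,6-trimethyl-4H-1,3-dioxin-4-one; 6 (E)-3-(dimethylamino)acrolein
Product: 9 6-methyl-4-oxo-4H-pyran-3-carbaldehyde, via acetylketene 7 (not isolated), via aminal cycloadduct 8 (not isolated)
Conditions: 5 (1.5 equiv), PhMe, 110 °C, N2 sweep
Reagents that add atoms: none
Why: Thermal retro-[4+2] of 5 releases acetylketene, which adds across the nucleophilic enamine C=C of 6 (acylketene–enamine hetero-Diels–Alder pyranone annulation) and then loses dimethylamine to give the 4-pyranone with the formyl group intact.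

**Step 4 (key step)**
Reactants: 4 benzyl 3,6-dioxo-5-[(triisopropylsilyl)oxy]cyclohexa-1,4-diene-1-carboxylate; 9 6-methyl-4-oxo-4H-pyran-3-carbaldehyde
Product: 10 benzyl 3,6-dihydroxy-2-[(6-methyl-4-oxo-4H-pyran-3-yl)carbonyl]-5-[(triisopropylsilyl)oxy]benzoate
Conditions: 9 (3 equiv), PhCF3, 450 nm LEDs, 20 °C, N2
Reagents that add atoms: none
Why: Photo-Friedel–Crafts acylation of a quinone, in which the excited quinone abstracts the formyl hydrogen of 9 and the resulting nucleophilic acyl radical (a one-electron acyl anion equivalent) adds to C2 of 4, the CH that is beta to both the ester and the C6 carbonyl, whereas the C4 enol-ether CH is deactivated; tautomerisation gives the acylhydroquinone, the silyl ether has no C–H next to oxygen for intramolecular hydrogen abstraction, and no stereocentre is formed.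

**Step 5**
Reactants: 10 benzyl 3,6-dihydroxy-2-[(6-methyl-4-oxo-4H-pyran-3-yl)carbonyl]-5-[(triisopropylsilyl)oxy]benzoate
Product: 13 benzyl 4,6-dihydroxy-3-(3-oxobutanoyl)-7-[(triisopropylsilyl)oxy]-2H-chromene-5-carboxylate (enol form of the 3-acetoacetylchroman-4-one), via dihydropyranone 11 (not isolated), via methylene triketone 12 (not isolated)
Conditions: Hantzsch ester (1.05 equiv), (PhO)2P(O)OH (20 mol %), CH2Cl2, 0 °C; then Et3N (2 equiv), rt
Reagents that add atoms: none
Why: Brønsted-acid-catalysed transfer hydrogenation delivers hydride to C2 of the protonated 3-acyl-4-pyranone (the position flanked by both carbonyls), and base then triggers a ring transposition by E1cB opening to the 2-methylene-1,3-diketone 12 and 6-endo oxa-Michael closure by the ortho phenol, which places the aryl oxygen on the new CH2 and frees the acetoacetyl chain; no stereocentre is kept.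

**Step 6**
Reactants: 10 benzyl 3,6-dihydroxy-2-[(6-methyl-4-oxo-4H-pyran-3-yl)carbonyl]-5-[(triisopropylsilyl)oxy]benzoate; 13 benzyl 4,6-dihydroxy-3-(3-oxobutanoyl)-7-[(triisopropylsilyl)oxy]-2H-chromene-5-carboxylate
Product: 16 (1S,3R,2'S,3'S)-7,8'-bis-O-TIPS 9,10'-dibenzyl ester of 18, via lactol 14 (not isolated), via enol ether adduct 15 (not isolated)
Conditions: 10 (1.0 equiv), 13 (1.1 equiv), TRIP N-triflylphosphoramide (10 mol %; the enantiomer that gives 1S), 5 Å MS, PhMe, −20 °C to rt
Reagents that add atoms: none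
Why: Proposed new method: the strong chiral Brønsted acid makes the ortho phenol of 10 close onto the pyranone C4 carbonyl with loss of water (10 to lactol 14 to a 10-oxopyrano[4,3-b]chromenylium ion paired with the chiral phosphoramidate anion), the side-chain enol carbon of 13 adds to C1 of this cation inside the ion pair and so sets C1 (S), and the same acid then protonates the C3=C4 enol ether of 15 so that the hemiketal formed from the C4-enol hydroxyl and the methyl ketone of the 13-derived half captures C3 and closes the dihydropyranone, with C3 (R), C2' (S) and C3' (S) settling under thermodynamic control in the cis-fused cage; the closest known reaction types are chiral-anion-directed additions of 1,3-dicarbonyl enols to benzopyrylium and isochromenylium ions and chiral phosphoric-acid-catalysed (spiro)ketalisations of enol ethers.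

**Step 7**
Reactants: 16 (1S,3R,2'S,3'S)-7,8'-bis-O-TIPS 9,10'-dibenzyl ester of 18
Product: 18 CNP0230818.1 (1S,3R,2'S,3'S), via dibenzyl ester 17 (not isolated)
Conditions: Et3N·3HF, THF, 0 °C to rt; then Pd/C, H2 (1 atm), rt
Reagents that add atoms: none
Why: Fluoride cleavage of the two aryl silyl ethers under near-neutral conditions and then hydrogenolysis of the two benzyl esters in the same flask; no strong acid or base touches the ketal cage, the tetrasubstituted chromone and vinylogous-ester double bonds are not reduced at 1 atm, and the four stereocentres are untouched.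

**Compound list**
1 | 2,3-dihydroxybenzoic acid | OC(=O)c1cccc(O)c1O | starting material
2 | benzyl 2,3-dihydroxybenzoate | O=C(OCc1ccccc1)c1cccc(O)c1O | intermediate
3 | benzyl 2-hydroxy-3-[(triisopropylsilyl)oxy]benzoate | O=C(OCc1ccccc1)c1cccc(O[Si](C(C)C)(C(C)C)C(C)C)c1O | intermediate
4 | benzyl 3,6-dioxo-5-[(triisopropylsilyl)oxy]cyclohexa-1,4-diene-1-carboxylate | O=C1C=C(C(=O)OCc2ccccc2)C(=O)C(O[Si](C(C)C)(C(C)C)C(C)C)=C1 | intermediate
5 | 2,2,6-trimethyl-4H-1,3-dioxin-4-one | CC1=CC(=O)OC(C)(C)O1 | starting material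
6 | (E)-3-(dimethylamino)acrolein | CN(C)/C=C/C=O | starting material
7 | acetylketene (3-oxobut-1-en-1-one) | CC(=O)C=C=O | intermediate
8 | 2-(dimethylamino)-6-methyl-4-oxo-3,4-dihydro-2H-pyran-3-carbaldehyde (racemic) | CC1=CC(=O)C(C=O)C(N(C)C)O1 | intermediate
9 | 6-methyl-4-oxo-4H-pyran-3-carbaldehyde | Cc1cc(=O)c(C=O)co1 | intermediate
10 | benzyl 3,6-dihydroxy-2-[(6-methyl-4-oxo-4H-pyran-3-yl)carbonyl]-5-[(triisopropylsilyl)oxy]benzoate | Cc1cc(=O)c(co1)C(=O)c1c(O)cc(O[Si](C(C)C)(C(C)C)C(C)C)c(O)c1C(=O)OCc1ccccc1 | intermediate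
11 | benzyl 3,6-dihydroxy-2-[(6-methyl-4-oxo-3,4-dihydro-2H-pyran-3-yl)carbonyl]-5-[(triisopropylsilyl)oxy]benzoate (racemic) | CC1=CC(=O)C(CO1)C(=O)c1c(O)cc(O[Si](C(C)C)(C(C)C)C(C)C)c(O)c1C(=O)OCc1ccccc1 | intermediate
12 | benzyl 3,6-dihydroxy-2-(2-methylidene-3,5-dioxohexanoyl)-5-[(triisopropylsilyl)oxy]benzoate | CC(=O)CC(=O)C(=C)C(=O)c1c(O)cc(O[Si](C(C)C)(C(C)C)C(C)C)c(O)c1C(=O)OCc1ccccc1 | intermediate
13 | benzyl 4,6-dihydroxy-3-(3-oxobutanoyl)-7-[(triisopropylsilyl)oxy]-2H-chromene-5-carboxylate | CC(=O)CC(=O)C1=C(O)c2c(OC1)cc(O[Si](C(C)C)(C(C)C)C(C)C)c(O)c2C(=O)OCc1ccccc1 | intermediate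
14 | benzyl 1,8-dihydroxy-3-methyl-10-oxo-7-[(triisopropylsilyl)oxy]-1H,10H-pyrano[4,3-b]chromene-9-carboxylate (lactol, racemic) | CC1=Cc2oc3cc(O[Si](C(C)C)(C(C)C)C(C)C)c(O)c(C(=O)OCc4ccccc4)c3c(=O)c2C(O)O1 | intermediate
15 | (1S)-C1 adduct: the 1H-pyrano[4,3-b]chromen-10-one of 14 with the 1-OH replaced by the central CH of the acetoacetyl chain of 13 (that CH is labile) | CC1=Cc2oc3cc(O[Si](C(C)C)(C(C)C)C(C)C)c(O)c(C(=O)OCc4ccccc4)c3c(=O)c2[C@@H](O1)C(C(C)=O)C(=O)C1=C(O)c2c(OC1)cc(O[Si](C(C)C)(C(C)C)C(C)C)c(O)c2C(=O)OCc1ccccc1 | intermediate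
16 | (1S,3R,2'S,3'S)-7,8'-bis-O-TIPS 9,10'-dibenzyl ester of 18 | C[C@@]12Cc3oc4cc(O[Si](C(C)C)(C(C)C)C(C)C)c(O)c(C(=O)OCc5ccccc5)c4c(=O)c3[C@@H](O1)[C@H]1C(=O)C3=C(O[C@@]1(C)O2)c1c(cc(O[Si](C(C)C)(C(C)C)C(C)C)c(O)c1C(=O)OCc1ccccc1)OC3 | intermediate
17 | (1S,3R,2'S,3'S)-9,10'-dibenzyl ester of 18 | C[C@@]12Cc3oc4cc(O)c(O)c(C(=O)OCc5ccccc5)c4c(=O)c3[C@@H](O1)[C@H]1C(=O)C3=C(O[C@@]1(C)O2)c1c(cc(O)c(O)c1C(=O)OCc1ccccc1)OC3 | intermediate
18 | CNP0230818.1, (1S,3R,2'S,3'S): 7,8-dihydroxy-3-methyl-10-oxo-3,4-dihydro-1H-pyrano[4,3-b]chromene-9-carboxylic acid unit joined by C1–C3' and the C3–O–C2' ketal bridge to an 8',9'-dihydroxy-2'-methyl-4'-oxo-2',3'-dihydro-4'H,5'H-pyrano[3,2-c]chromene-10'-carboxylic acid unit | C[C@@]12Cc3oc4cc(O)c(O)c(C(=O)O)c4c(=O)c3[C@@H](O1)[C@H]1C(=O)C3=C(O[C@@]1(C)O2)c1c(cc(O)c(O)c1C(=O)O)OC3 | target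

**Step count and risks**
Total steps: 7. Longest linear sequence: 6 (steps 1, 2, 4, 5, 6, 7).

The three steps most likely to fail are steps 4, 5 and 6; step 6 is the most exposed.

Step 4 (photoacylation with a heteroaryl-type aldehyde; hydrogen donation by 9 and regiochemistry are untested). The fallback builds the pyranone after the arene instead of before it. It sets out from 4, which is photoacylated under the same light source with acetaldehyde (10 equiv), the best-behaved substrate class for this reaction, to give benzyl 2-acetyl-3,6-dihydroxy-5-[(triisopropylsilyl)oxy]benzoate F1. Condensation with N,N-dimethylformamide dimethyl acetal (PhMe, 80 °C) gives the enaminone benzyl 2-[(2E)-3-(dimethylamino)prop-2-enoyl]-3,6-dihydroxy-5-[(triisopropylsilyl)oxy]benzoate F2. Acetylketene 7, generated from 5 (PhMe, 110 °C), then adds across the enaminone C=C and loses dimethylamine, and the route is rejoined at 10.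

Step 5 (hydride may instead be delivered to the dehydrated chromenylium form of 10, giving the fulvic-type skeleton, or 12 may be over-reduced). The fallback moves the aryl oxygen first and reduces afterwards. It sets out from 10, which with DBU (10 mol %, CH2Cl2, rt) undergoes phenoxide oxa-Michael addition at pyranone C2 and E1cB opening to give isolable benzyl 6-hydroxy-4-oxo-3-(3-oxobutanoyl)-7-[(triisopropylsilyl)oxy]-4H-chromene-5-carboxylate F3. 1,4-Reduction of this 3-acylchromone with L-Selectride Li[BH(sec-Bu)3] (3.2 equiv, THF, −78 °C, two equivalents being consumed by the phenols; NH4Cl quench) gives the chromanone directly, and the route is rejoined at 13.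

Step 6 (enantiocontrol at C1 may be eroded by reversible ring opening before the cage locks; 13 may cyclodehydrate to the less nucleophilic pyranone; an isomeric ketal may compete). The fallback replaces catalyst control by resolution. It sets out from 10 and 13, which are combined with the achiral acid (PhO)2P(O)OH (20 mol %, 4 Å MS, PhMe, 40 °C) under thermodynamic control to give 16 as a racemate together with its mirror image ent-16 F4. The enantiomers are separated by preparative SFC on an amylose tris(3,5-dimethylphenylcarbamate) phase, and the (1S,3R,2'S,3'S) enantiomer rejoins the route at 16.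

**Further compounds**
F1 | step 4 | benzyl 2-acetyl-3,6-dihydroxy-5-[(triisopropylsilyl)oxy]benzoate | CC(=O)c1c(O)cc(O[Si](C(C)C)(C(C)C)C(C)C)c(O)c1C(=O)OCc1ccccc1
F2 | step 4 | benzyl 2-[(2E)-3-(dimethylamino)prop-2-enoyl]-3,6-dihydroxy-5-[(triisopropylsilyl)oxy]benzoate | CN(C)/C=C/C(=O)c1c(O)cc(O[Si](C(C)C)(C(C)C)C(C)C)c(O)c1C(=O)OCc1ccccc1
F3 | step 5 | benzyl 6-hydroxy-4-oxo-3-(3-oxobutanoyl)-7-[(triisopropylsilyl)oxy]-4H-chromene-5-carboxylate | CC(=O)CC(=O)c1coc2cc(O[Si](C(C)C)(C(C)C)C(C)C)c(O)c(C(=O)OCc3ccccc3)c2c1=O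
F4 | step 6 | ent-16, the (1R,3S,2'R,3'R) mirror image of 16 | C[C@]12Cc3oc4cc(O[Si](C(C)C)(C(C)C)C(C)C)c(O)c(C(=O)OCc5ccccc5)c4c(=O)c3[C@H](O1)[C@@H]1C(=O)C3=C(O[C@]1(C)O2)c1c(cc(O[Si](C(C)C)(C(C)C)C(C)C)c(O)c1C(=O)OCc1ccccc1)OC3
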